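**Conventions and assumption**

Atom numbering used throughout: pyrrole N–C9a–C1–C2–C3; ring B C9a–C9–C10–C11–C12–C1 with the ethyl group (C16–C17) on C10; lactone D C11–O–C14(=O)–C13(CH3)–C12; azepine N–C5–C6–C7–C8–C9–C9a; lactone E C18–C19–C20(CH3)–C21(=O)–O on C3. Compound numbers 1–23 are those of the compound list.

Assumption: the C13 configuration drawn for 21 is the one predicted by the insertion model given at step 16; every later step avoids base so that it is kept.

## Analysis of the target

The target is a pentacyclic Stemona-type alkaloid built on a fully substituted pyrrole that is fused to a carbocycle (ring B) and bridged from N to C9 by four methylenes (azepine, C5–C8). A γ-lactone (lactone D) is cis-fused to ring B across C11–C12, and a second α-methyl-γ-butyrolactone (lactone E) hangs from the pyrrole α-carbon C3 through C18. There are seven stereocentres (9R,10R,11S,12R,13R,18S,20S). Around ring B, H9/H10 and H10/H11 are trans (the ethyl group is anti to both C8 and the C11 oxygen), whereas H11, H12 and H13 are all cis, so the C13 methyl group sits on the concave face of the B/D bicycle, syn to the C12–C1 bond; lactone E is α,γ-cis. The sensitive points are the electron-rich pyrrole (acids, oxidants, electrophiles), the pyrrolylic C18–O bond, which can ionize, and the two α-carbonyl centres C13 and C20, of which C13 is in the more crowded orientation and would suffer from any enolization. The difficulty is the block of five contiguous stereocentres C9–C13 on a ring fused to a heteroaromatic, together with the remote C18/C20 pair that no ring relays. The strategy rests on the C12–H bond cis to the C11 oxygen: it is pseudo-axial on the ring B half-chair, parallel to the pyrrole π-system through C1, and five atoms away from the α-carbon of an acyl group placed on the C11 oxygen. C12–C13 and lactone D can therefore be made from an unfunctionalized C12 methylene by carbenoid C–H insertion.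

## Retrosynthetic reasoning

**23 ⇒ 22 ⇒ 21 (C21–O acyl bond, then C18–H).** Lactone E is opened to hydroxy ester 22 and C18 is taken back to the ketone of 21. C18 is an isolated pyrrolylic carbinol centre whose configuration can be imposed by a chiral reducing catalyst on an aryl ketone, and a γ-hydroxy ester closes without activation. C20 is then the only stereocentre the side chain has to bring along. The forward reduction must leave lactone D and the ester alone and must not enolize C13 or C20.

**21 ⇒ 20 (C12–C13, the key cut).** Lactone D is cut at C12–C13 and not at one of its C–O bonds. A C–O cut would force C12 to be carried as an epimerizable, pyrrolylic, α-branched acid side chain. The C12–C13 cut returns C12 to a plain methylene and puts all the work on the C11 oxygen, which only has to carry an α-diazopropionyl group (20). Forward, a metal carbenoid at C13 must insert into the C12–H bond cis to that oxygen, which makes the ring, the bond and the C12 and C13 centres in one step. The C3 keto ester is already in place in 20 because it lowers the nucleophilicity of the pyrrole.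

**20 ⇒ 19 ⇒ 18 (diazo group, then the C11–O ester bond).** The diazo group is traced to an acetyl group (deacylative diazo transfer on the α-methyl β-keto ester 19) and the ester to alcohol 18. This pair is preferred to displacing a secondary α-bromo ester with a sulfonylhydrazide, where base-induced elimination to the acrylate competes.

**18 ⇒ 17 ⇒ 13 + 16 (C3–C18).** The side chain is attached by Friedel–Crafts acylation of the only free α-position of pyrrole 13 with acid chloride 16, the C11 oxygen being silylated (17) while the acid chloride is present. 16 comes from diester 14 through half ester 15, so C20 is bought and not made.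

**13 ⇒ 12 ⇒ 11 (N–C9a and N–C3).** Both C–N bonds of the pyrrole are cut together. Because the nitrogen is tethered to C9 through C5–C8, the condensation that makes the pyrrole also closes the azepine. The precursor is the amino 1,4-keto aldehyde 12, stored as carbamate 11. This reduces the tricycle to a tetrasubstituted cyclohexanone whose stereocentres sit on a chair.

**11 ⇒ 10 ⇒ 9 ⇒ 8 ⇒ 6 + 7 (C2=C3 cleavage, C1–C2, C6–C7).** The aldehyde comes from oxidative cleavage of the allyl group of 10, and that allyl group from alkylation of the less substituted enolate of 9. The aminobutyl chain of 9 is assembled by cross-metathesis of the allyl group of 6 with allyl carbamate 7 (8) and saturation. The chain is finished before the second allyl group arrives, so the two alkenes never coexist.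

**6 ⇒ 5 ⇒ 4 ⇒ 3 ⇒ 2 ⇒ 1 (C10–C16 and C9–C8).** Conjugate addition of an ethyl group to enone 4 and allylation of the resulting enolate 5 set C10 and C9. The single stereocentre of 4 (the later C11) directs the ethyl group anti, and the ethyl group then directs the allyl group anti, so the three ring B centres derive from one. 4 is reached from the achiral enone ketal 1 by asymmetric carbonyl reduction (2), silylation (3) and ketal hydrolysis.

## Alternatives that were turned down

**Alternative 1:** Disconnection of C9–C10 by a ring-contracting ester-enolate Claisen rearrangement. The substrate is the pyrrole-fused δ-lactone A2, whose acyl carbon sits on the C9 methylene and whose alkoxy carbon C12 carries a but-1-enyl group. LiN(SiMe3)2 and Me3SiCl would give the silyl ketene acetal, which rearranges through a bridged boat transition state to the trans dihydroindole acid A1; C9–C10 forms, O–C12 breaks and a C11=C12 double bond remains.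
- For it: a concerted step closes the carbocycle and transfers one carbinol centre into both C9 and C10; enolization of A2 is easy because C9 is flanked by pyrrole and carbonyl; no diazo compound is needed. On setting C9/C10 it is as good as the conjugate addition–allylation used here.
- Against it: the step addresses two of the five ring B centres. From A1, C11, C12, C13 and lactone D are all still missing and must come from a hydroboration that relies on one allylic ethyl group plus a separate lactone annulation. The C9 carboxyl is at the wrong oxidation level for the azepine and costs reduction, olefination, metathesis and hydrogenation. In the bridged boat the trans relationship requires the (Z)-alkene of A2, whose inside substituent is pressed against the pyrrole carbon C1.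
- Comparison: the chosen route spends its key step where the target is hardest (C12, C13, lactone D) and gets C9–C11 from a cyclohexanone chair, with fewer steps overall.

**Alternative 2:** Disconnection of C9a–C9 and N–C5 in one operation. The substrate is the N–H pyrrole A4, which already carries both lactones and a cross-conjugated dienone chain on C10. Sc(OTf)3 would trigger attack of the free pyrrole α-carbon on the enone β-carbon C9 (6-exo, ring B), and DBU would then add the pyrrole nitrogen to the vinyl ketone terminus C5 (7-endo, azepine), giving the 7-oxo compound A3.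
- For it: two rings and two bonds in one flask from a late, convergent intermediate. On rings per step and on convergence it is stronger than the chosen key step, which closes one ring.
- Against it: a divinyl ketone under a Lewis acid is also a Nazarov substrate and a Michael polymerization partner. C9 is set by acyclic 1,2-induction from C10 in a reversible addition. The 7-endo aza-Michael addition of a weakly nucleophilic pyrrole nitrogen is uphill. A3 carries a C7 carbonyl that must be excised in the presence of two lactones and a pyrrole (at least two more steps, with hydrazine or desulfurization conditions that endanger the lactones). A4 requires lactone D with C11–C13 to be built on an open chain.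
- Comparison: the chosen route gives up the double closure but creates C12 and C13 on a rigid tricycle and leaves no superfluous functional group.

**Alternative 3:** Disconnection of C10–C11 with lactone D closed in the same operation. The substrate is the pyrroloazepine A6, with an (E)-allylsilane on C9 and, on C1, a chain carrying the C11 aldehyde, the C13 methyl group and a methyl ester. BF3·OEt2 would activate the aldehyde, the allylsilane γ-carbon C10 would attack through a chair-like transition state, and the C11 hydroxyl would lactonize, giving the 10-vinyl compound A5, to be hydrogenated to the target.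
- For it: two rings and two stereocentres (C10, C11) in one step, no diazo chemistry, and the vinyl-to-ethyl adjustment is trivial. On ring count it is stronger than the chosen step and on stereocentres it is equal.
- Against it: A6 holds C12 as a centre that is at once α to an aldehyde and pyrrolylic, next to the α-ester centre C13; these are exactly the two centres most prone to epimerize and they would be carried through several steps. BF3·OEt2 meets an electron-rich pyrrole, a pyrrolylic lactone C–O bond and a pyrrolylic allylsilane prone to protodesilylation. The chair must deliver C10/C11 anti and the correct sense relative to C9 from a flexible tether.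
- Comparison: the chosen route makes C12 and C13 last, from a methylene group, so they are never exposed in an acyclic, enolizable form.

Key step: step 16

## Route

Step 1
Reactants: 1 1,4-dioxaspiro[4.5]dec-6-en-8-one
Product: 2 (8R)-1,4-dioxaspiro[4.5]dec-6-en-8-ol
Conditions: RuCl(p-cymene)[(R,R)-TsDPEN] (1 mol%), HCO2Na, n-Bu4NCl (cat.), CH2Cl2–H2O, rt
Reagents that add atoms: none
Why: Noyori–Ikariya asymmetric transfer hydrogenation reduces the enone carbonyl 1,2; the alkenyl arm takes the place an aryl group has in the hydride-transfer transition state, so the (R,R)-ligand should give the 8R alcohol.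

Step 2
Reactants: 2 (8R)-1,4-dioxaspiro[4.5]dec-6-en-8-ol
Product: 3 tert-butyl{[(8R)-1,4-dioxaspiro[4.5]dec-6-en-8-yl]oxy}dimethylsilane
Conditions: TBSCl, imidazole, DMF, rt
Reagents that add atoms: tert-butyldimethylsilyl chloride, CC(C)(C)[Si](C)(C)Cl
Why: Standard silylation of a secondary allylic alcohol; the bulky silyl ether is the later stereodirecting group and the C11 oxygen protection.

Step 3
Reactants: 3 tert-butyl{[(8R)-1,4-dioxaspiro[4.5]dec-6-en-8-yl]oxy}dimethylsilane
Product: 4 (4R)-4-[(tert-butyldimethylsilyl)oxy]cyclohex-2-en-1-one
Conditions: PPTS (cat.), acetone–H2O, 45 °C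
Reagents that add atoms: water, O
Why: Mild acid hydrolysis of the allylic dioxolane (allyl-stabilized oxocarbenium ion) unveils the enone with the carbonyl transposed; the silyl ether and the stereocentre are untouched.

Step 4
Reactants: 4 (4R)-4-[(tert-butyldimethylsilyl)oxy]cyclohex-2-en-1-one
Product: 6 (2R,3R,4R)-4-[(tert-butyldimethylsilyl)oxy]-3-ethyl-2-(prop-2-en-1-yl)cyclohexan-1-one, via ethylzinc enolate 5 (not isolated)
Conditions: Et2Zn, Cu(OTf)2 (2 mol%), P(OEt)3 (4 mol%), toluene, −30 °C; then allyl acetate, Pd(PPh3)4 (4 mol%), 0 °C
Reagents that add atoms: diethylzinc, CC[Zn]CC; allyl acetate, C=CCOC(C)=O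
Why: Copper-catalysed conjugate addition puts the ethyl group on the face anti to the C4 silyloxy group (C10 trans to the C11 oxygen), and the regiodefined zinc enolate 5 is allylated through a π-allylpalladium complex anti to the new ethyl group (C9 trans to C10). The silyloxy group is γ to the enolate carbon and cannot be eliminated, and the all-trans, all-equatorial product is also the thermodynamic one.

Step 5
Reactants: 6 (2R,3R,4R)-4-[(tert-butyldimethylsilyl)oxy]-3-ethyl-2-(prop-2-en-1-yl)cyclohexan-1-one; 7 tert-butyl N-(prop-2-en-1-yl)carbamate
Product: 8 tert-butyl N-{(2E)-4-[(1R,2R,3R)-3-[(tert-butyldimethylsilyl)oxy]-2-ethyl-6-oxocyclohexyl]but-2-en-1-yl}carbamate (E/Z mixture expected)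
Conditions: 7 (3 equiv), second-generation Hoveyda–Grubbs catalyst (5 mol%), CH2Cl2, 40 °C
Reagents that add atoms: none
Why: Olefin cross-metathesis of the unhindered terminal allyl group with excess allyl carbamate completes the four-carbon chain C8–C5 and brings in the nitrogen; the alkene geometry is irrelevant because the double bond is saturated next.

Step 6
Reactants: 8 tert-butyl N-{(2E)-4-[(1R,2R,3R)-3-[(tert-butyldimethylsilyl)oxy]-2-ethyl-6-oxocyclohexyl]but-2-en-1-yl}carbamate
Product: 9 tert-butyl N-{4-[(1R,2R,3R)-3-[(tert-butyldimethylsilyl)oxy]-2-ethyl-6-oxocyclohexyl]butyl}carbamate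
Conditions: H2 (1 atm), Pd/C, EtOAc, rt
Reagents that add atoms: none
Why: Catalytic hydrogenation of the disubstituted alkene; ketone, carbamate and silyl ether are inert under these conditions.

Step 7
Reactants: 9 tert-butyl N-{4-[(1R,2R,3R)-3-[(tert-butyldimethylsilyl)oxy]-2-ethyl-6-oxocyclohexyl]butyl}carbamate
Product: 10 tert-butyl N-{4-[(1R,2R,3R)-3-[(tert-butyldimethylsilyl)oxy]-2-ethyl-6-oxo-5-(prop-2-en-1-yl)cyclohexyl]butyl}carbamate (both configurations at the allyl-bearing carbon)
Conditions: LiN(i-Pr)2 (2.2 equiv), THF, −78 °C; allyl bromide (1.2 equiv), −78 → −40 °C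
Reagents that add atoms: allyl bromide, C=CCBr
Why: After the first equivalent of base has taken the carbamate N–H, kinetic deprotonation occurs at the unsubstituted α′-methylene and the enolate is C-allylated (the lithium carbamate is a poor nucleophile at this temperature). The new centre becomes the sp2 carbon C1 later, and C9 stays in its favoured equatorial orientation.

Step 8
Reactants: 10 tert-butyl N-{4-[(1R,2R,3R)-3-[(tert-butyldimethylsilyl)oxy]-2-ethyl-6-oxo-5-(prop-2-en-1-yl)cyclohexyl]butyl}carbamate
Product: 11 tert-butyl N-{4-[(1R,2R,3R)-3-[(tert-butyldimethylsilyl)oxy]-2-ethyl-6-oxo-5-(2-oxoethyl)cyclohexyl]butyl}carbamate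
Conditions: O3, CH2Cl2–MeOH, −78 °C; then Me2S, −78 °C → rt
Reagents that add atoms: ozone, [O-][O+]=O
Why: Ozonolysis with reductive work-up cuts the only alkene to the aldehyde and so produces the 1,4-keto aldehyde (C9a ketone, C3 aldehyde) needed for the pyrrole.

Step 9
Reactants: 11 tert-butyl N-{4-[(1R,2R,3R)-3-[(tert-butyldimethylsilyl)oxy]-2-ethyl-6-oxo-5-(2-oxoethyl)cyclohexyl]butyl}carbamate
Product: 13 tricyclic pyrrole silyl ether, (9R,10R,11R)-11-[(tert-butyldimethylsilyl)oxy]-10-ethyl-4,5,6,7-tetrahydroindole-type core with N and C9 bridged by C5–C8 (C2–H and C3–H free), via amino keto aldehyde 12 (not isolated)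
Conditions: TFA, CH2Cl2, 0 °C; evaporate; then NaOAc, AcOH, ClCH2CH2Cl (0.02 M), 50 °C
Reagents that add atoms: none
Why: Acidolysis of the carbamate frees the primary amine (12, as its salt), which on buffering condenses with the C9a ketone through the four-carbon tether (seven-membered ring) and with the C3 aldehyde in an intramolecular Paal–Knorr reaction. Aromatization makes the sequence irreversible, closes pyrrole and azepine together and removes the stereocentre at C1.

Step 10
Reactants: 14 dimethyl (2S)-2-methylbutanedioate
Product: 15 (3S)-4-methoxy-3-methyl-4-oxobutanoic acid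
Conditions: LiOH·H2O (1.0 equiv), THF–H2O, 0 °C; then 1 M HCl
Reagents that add atoms: lithium hydroxide, [Li+].[OH-]
Why: The ester on the methylene-bound carboxyl is saponified faster than the α-branched one, and the carboxylate formed shields the second ester from hydroxide; one equivalent of base at 0 °C does not enolize C20.

Step 11
Reactants: 15 (3S)-4-methoxy-3-methyl-4-oxobutanoic acid
Product: 16 methyl (2S)-4-chloro-2-methyl-4-oxobutanoate
Conditions: (COCl)2, DMF (cat.), CH2Cl2, 0 °C → rt
Reagents that add atoms: oxalyl chloride, ClC(=O)C(Cl)=O
Why: Standard acid chloride formation through the chloroiminium catalyst; the stereocentre is β to the acyl chloride and cannot be lost through a ketene.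

Step 12
Reactants: 13 tricyclic pyrrole silyl ether; 16 methyl (2S)-4-chloro-2-methyl-4-oxobutanoate
Product: 17 methyl (2S)-4-[(9R,10R,11R)-11-[(tert-butyldimethylsilyl)oxy]-10-ethyl-tricycl-3-yl]-2-methyl-4-oxobutanoate (C3 keto ester of 13)
Conditions: Et2AlCl (1.2 equiv), CH2Cl2, 0 °C; then 16, 0 °C
Reagents that add atoms: none
Why: Friedel–Crafts acylation at the only free α-position (C3) of the electron-rich trialkylpyrrole. The dialkylaluminium chloride activates the acid chloride and consumes the HCl as ethane, which spares the silyl ether and the acid-sensitive pyrrole.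

Step 13
Reactants: 17 methyl (2S)-4-[(9R,10R,11R)-11-[(tert-butyldimethylsilyl)oxy]-10-ethyl-tricycl-3-yl]-2-methyl-4-oxobutanoate
Product: 18 methyl (2S)-4-[(9R,10R,11R)-10-ethyl-11-hydroxy-tricycl-3-yl]-2-methyl-4-oxobutanoate (C11 alcohol)
Conditions: HF·pyridine, THF, 0 °C → rt
Reagents that add atoms: none
Why: Fluoride-mediated desilylation under non-basic conditions; the acylated pyrrole now tolerates acid, and neither C20 nor the ketone α-position is exposed to base.

Step 14
Reactants: 18 methyl (2S)-4-[(9R,10R,11R)-10-ethyl-11-hydroxy-tricycl-3-yl]-2-methyl-4-oxobutanoate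
Product: 19 C11 2-methyl-3-oxobutanoate of 18 (both configurations at the new α-carbon)
Conditions: ethyl 2-methyl-3-oxobutanoate (5 equiv), DMAP (0.3 equiv), toluene, reflux, 4 Å molecular sieves
Reagents that add atoms: ethyl 2-methyl-3-oxobutanoate, CCOC(=O)C(C)C(C)=O
Why: DMAP-catalysed transesterification of a β-keto ester proceeds through the acylketene, so it acylates the secondary C11 alcohol without touching the simple methyl ester or C20.

Step 15
Reactants: 19 C11 2-methyl-3-oxobutanoate of 18
Product: 20 C11 2-diazopropanoate of 18 (9R,10R,11R; side chain 2S)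
Conditions: p-ABSA (1.5 equiv), DBU (1.5 equiv), MeCN, 0 °C → rt
Reagents that add atoms: 4-acetamidobenzenesulfonyl azide, CC(=O)Nc1ccc(cc1)S(=O)(=O)N=[N+]=[N-]
Why: Regitz deacylative diazo transfer: the β-keto ester enolate attacks the sulfonyl azide and the adduct fragments with transfer of the acetyl group to the sulfonamide nitrogen, leaving the α-diazopropionate. The C19 methylene next to the aryl ketone is not acidic enough to react, and an α-bromopropionate route is avoided because elimination to the acrylate competes there.

Step 16
Reactants: 20 C11 2-diazopropanoate of 18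
Product: 21 tetracyclic lactone D keto ester (9R,10R,11S,12R,13R; side chain 20S), methyl (2S)-2-methyl-4-oxo-4-(tetracycl-3-yl)butanoate
Conditions: Rh2(esp)2 (1 mol%; esp = α,α,α′,α′-tetramethyl-1,3-benzenedipropanoate), CH2Cl2, −40 → 0 °C, slow addition of 20 (final 0.01 M)
Reagents that add atoms: none
Why: Rh2(esp)2 takes up the diazo carbon and expels dinitrogen, giving an electrophilic dirhodium carbenoid at C13 whose empty p-orbital accepts the C12–H bond in a three-centre, hydride-transfer-like transition state; C12–C13 forms as the metal leaves, with retention at C12. The closest known reaction type is the dirhodium-catalysed intramolecular 1,5 C–H insertion of α-alkyl-α-diazo esters and diazoacetates that gives γ-lactones and cyclopentanes. Lactone D is closed by this 1,5-insertion through a five-membered array (C13–C14–O–C11–C12), and it is cis-fused because the reacting hydrogen is the pseudo-axial one gauche to the equatorial C11 oxygen; a trans-fused lactone is not impossible in principle but would have to use the unactivated pseudo-equatorial hydrogen. C12 is controlled by C11: the new bond takes the place of the hydrogen cis to the oxygen. C13 is controlled by the fit of catalyst and substrate: metal and methyl group lie on opposite faces of the forming ring and the dirhodium core can only sit on the open convex face, so the methyl group should end under ring B and H13 cis to H12, as the cis-selective insertions of α-alkyl diazo esters suggest. The step needs site selectivity over the tertiary C10–H, which is also cis to the oxygen and 1,5 to the carbenoid: only the pseudo-axial C12–H is aligned with the pyrrole π-system through C1 and so is the better hydride donor, while C10–H is screened by the ethyl group and the C8 methylene. It also needs chemoselectivity: the C3 acyl group lowers the nucleophilicity of the pyrrole toward the carbenoid, and the 1,2-hydride shift to the acrylate is slow for a methyl group and is held back further by low temperature, high dilution and the hindered bridging carboxylate.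

Step 17
Reactants: 21 tetracyclic lactone D keto ester
Product: 23 target, (9R,10R,11S,12R,13R,18S,20S)-bis-lactone, via hydroxy ester 22 (not isolated)
Conditions: (R)-2-methyl-CBS-oxazaborolidine (0.2 equiv), catecholborane (1.5 equiv), toluene, −78 → −20 °C; MeOH; then PPTS (cat.), CH2Cl2, rt
Reagents that add atoms: none
Why: Corey–Bakshi–Shibata reduction: the basic vinylogous-amide carbonyl binds the oxazaborolidine boron with the pyrrolyl group as the large substituent, so the (R)-catalyst should deliver hydride to give the 18S carbinol 22. The γ-hydroxy ester then lactonizes with loss of methanol and retention at C18, giving the α,γ-cis lactone E. No base is present, so C13 and C20 are not enolized.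

## Compound list

1 | 1,4-dioxaspiro[4.5]dec-6-en-8-one | O=C1C=CC2(CC1)OCCO2 | starting material
2 | (8R)-1,4-dioxaspiro[4.5]dec-6-en-8-ol | O[C@H]1C=CC2(OCCO2)CC1 | intermediate
3 | tert-butyl{[(8R)-1,4-dioxaspiro[4.5]dec-6-en-8-yl]oxy}dimethylsilane | CC(C)(C)[Si](C)(C)O[C@H]1C=CC2(OCCO2)CC1 | intermediate
4 | (4R)-4-[(tert-butyldimethylsilyl)oxy]cyclohex-2-en-1-one | O=C1C=C[C@H](O[Si](C)(C)C(C)(C)C)CC1 | intermediate
5 | ethylzinc enolate of (3R,4R)-4-[(tert-butyldimethylsilyl)oxy]-3-ethylcyclohexanone (enolate double bond C1=C2) | CC[C@H]1[C@H](O[Si](C)(C)C(C)(C)C)CCC(O[Zn]CC)=C1 | intermediate (not isolated)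
6 | (2R,3R,4R)-4-[(tert-butyldimethylsilyl)oxy]-3-ethyl-2-(prop-2-en-1-yl)cyclohexan-1-one | CC[C@H]1[C@H](O[Si](C)(C)C(C)(C)C)CCC(=O)[C@@H]1CC=C | intermediate
7 | tert-butyl N-(prop-2-en-1-yl)carbamate | C=CCNC(=O)OC(C)(C)C | starting material
8 | tert-butyl N-{(2E)-4-[(1R,2R,3R)-3-[(tert-butyldimethylsilyl)oxy]-2-ethyl-6-oxocyclohexyl]but-2-en-1-yl}carbamate | CC[C@H]1[C@H](O[Si](C)(C)C(C)(C)C)CCC(=O)[C@@H]1C/C=C/CNC(=O)OC(C)(C)C | intermediate
9 | tert-butyl N-{4-[(1R,2R,3R)-3-[(tert-butyldimethylsilyl)oxy]-2-ethyl-6-oxocyclohexyl]butyl}carbamate | CC[C@H]1[C@H](O[Si](C)(C)C(C)(C)C)CCC(=O)[C@@H]1CCCCNC(=O)OC(C)(C)C | intermediate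
10 | tert-butyl N-{4-[(1R,2R,3R)-3-[(tert-butyldimethylsilyl)oxy]-2-ethyl-6-oxo-5-(prop-2-en-1-yl)cyclohexyl]butyl}carbamate (mixture at ring C5) | CC[C@H]1[C@H](O[Si](C)(C)C(C)(C)C)CC(CC=C)C(=O)[C@@H]1CCCCNC(=O)OC(C)(C)C | intermediate
11 | tert-butyl N-{4-[(1R,2R,3R)-3-[(tert-butyldimethylsilyl)oxy]-2-ethyl-6-oxo-5-(2-oxoethyl)cyclohexyl]butyl}carbamate | CC[C@H]1[C@H](O[Si](C)(C)C(C)(C)C)CC(CC=O)C(=O)[C@@H]1CCCCNC(=O)OC(C)(C)C | intermediate
12 | (2R,3R,4R)-2-(4-aminobutyl)-4-[(tert-butyldimethylsilyl)oxy]-3-ethyl-6-(2-oxoethyl)cyclohexan-1-one (as trifluoroacetate salt) | CC[C@H]1[C@H](O[Si](C)(C)C(C)(C)C)CC(CC=O)C(=O)[C@@H]1CCCCN | intermediate (not isolated)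
13 | tricyclic pyrrole silyl ether, (9R,10R,11R)-11-[(tert-butyldimethylsilyl)oxy]-10-ethyl; pyrrole fused to ring B, N and C9 bridged by C5–C8 | CC[C@H]1[C@H](O[Si](C)(C)C(C)(C)C)Cc2ccn3c2[C@@H]1CCCC3 | intermediate
14 | dimethyl (2S)-2-methylbutanedioate | COC(=O)C[C@H](C)C(=O)OC | starting material
15 | (3S)-4-methoxy-3-methyl-4-oxobutanoic acid | OC(=O)C[C@H](C)C(=O)OC | intermediate
16 | methyl (2S)-4-chloro-2-methyl-4-oxobutanoate | ClC(=O)C[C@H](C)C(=O)OC | intermediate
17 | methyl (2S)-4-[(9R,10R,11R)-11-[(tert-butyldimethylsilyl)oxy]-10-ethyl-tricycl-3-yl]-2-methyl-4-oxobutanoate | CC[C@H]1[C@H](O[Si](C)(C)C(C)(C)C)Cc2cc(C(=O)C[C@H](C)C(=O)OC)n3c2[C@@H]1CCCC3 | intermediate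
18 | methyl (2S)-4-[(9R,10R,11R)-10-ethyl-11-hydroxy-tricycl-3-yl]-2-methyl-4-oxobutanoate | CC[C@H]1[C@H](O)Cc2cc(C(=O)C[C@H](C)C(=O)OC)n3c2[C@@H]1CCCC3 | intermediate
19 | C11 2-methyl-3-oxobutanoate ester of 18 (mixture at the keto ester α-carbon) | CC[C@H]1[C@H](OC(=O)C(C)C(C)=O)Cc2cc(C(=O)C[C@H](C)C(=O)OC)n3c2[C@@H]1CCCC3 | intermediate
20 | C11 2-diazopropanoate ester of 18 (key-step precursor) | CC[C@H]1[C@H](OC(=O)C(C)=[N+]=[N-])Cc2cc(C(=O)C[C@H](C)C(=O)OC)n3c2[C@@H]1CCCC3 | intermediate
21 | tetracyclic lactone D keto ester (9R,10R,11S,12R,13R; 20S) (key-step product) | CC[C@H]1[C@@H]2OC(=O)[C@H](C)[C@@H]2c2cc(C(=O)C[C@H](C)C(=O)OC)n3c2[C@@H]1CCCC3 | intermediate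
22 | (18S)-hydroxy ester of 21 | CC[C@H]1[C@@H]2OC(=O)[C@H](C)[C@@H]2c2cc([C@@H](O)C[C@H](C)C(=O)OC)n3c2[C@@H]1CCCC3 | intermediate (not isolated)
23 | target bis-lactone (9R,10R,11S,12R,13R,18S,20S), CNP0232452.6 | CC[C@H]1[C@@H]2OC(=O)[C@H](C)[C@@H]2c2cc([C@@H]3C[C@H](C)C(=O)O3)n3c2[C@@H]1CCCC3 | target

## Step count and least certain steps

Total: 17 steps. Longest linear sequence: 15 steps (steps 1–9 and 12–17); steps 10 and 11 form the side branch that joins at step 12.

**Step 16 (key step).** What may go wrong: insertion at the wrong C–H bond (the tertiary C10–H is equally cis to the ester oxygen), 1,2-hydride migration from the methyl group giving the acrylate ester, or the opposite facial orientation of the methyl group at C13. All three depend on small energy differences in a reactive carbenoid.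
Fallback (sets out from 13, returns at 21): build C12–C13 by enolate chemistry. Removal of the silyl group from 13 with n-Bu4NF would give the tricyclic C11 alcohol F1, and Parikh–Doering oxidation (SO3·pyridine, DMSO, i-Pr2NEt) the C11 ketone F2, whose enolate forms toward C12 because that side is conjugated with the pyrrole. Alkylation of this enolate (LiN(SiMe3)2, then methyl 2-bromopropanoate) would give the C12-alkylated keto ester F3, with C12 free to equilibrate. NaBH4 should deliver hydride axially and place the C11 hydroxyl equatorial and trans to the ethyl group; acid-catalysed lactonization of the cis-disposed hydroxy ester would then give the cis-fused lactone F4. F4 has no other acidic site, so deprotonation with LiN(i-Pr)2 and protonation of the enolate from the convex face by a hindered phenol would set C13 (lactone F5). Acylation of F5 at C3 with 16 under the conditions of step 12 would reach 21.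

**Step 17.** What may go wrong: poor enantiofacial control on a hindered, electron-rich ketone, or ionization of the pyrrolylic carbinol with loss of configuration or over-reduction.
Fallback (sets out from 21, returns at 23): thermodynamic control at C18. Luche reduction (NaBH4, CeCl3·7H2O, MeOH) and lactonization would give 23 together with its C18 epimer F6. Because the C18–O bond is pyrrolylic, a catalytic Brønsted acid should open it reversibly, and re-closure favours the α,γ-cis lactone 23; F6 would be equilibrated and recycled.

**Step 12.** What may go wrong: acylation at C2 in place of C3, acid-induced oligomerization of the trialkylpyrrole, or loss of the silyl ether to liberated HCl.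
Fallback (sets out from 15 and 13, returns at 17): Vilsmeier–Haack acylation. 15 would be converted through 16 and dimethylamine into the dimethylamide F7. Its chloroiminium salt (POCl3) is a milder and more α-selective electrophile, and hydrolysis of the iminium adduct with aqueous NaOAc would give 17.

**Step 9.** What may go wrong: acid-induced cyclodehydration of the 1,4-keto aldehyde to a furan or an aldol reaction before the amine is free, partial loss of the silyl ether, or oligomeric imine formation. Transient enamine formation toward C9 could also erode that centre, although the trans arrangement is the favoured one.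
Fallback (sets out from 9, returns at 13): unmask the nitrogen under neutral conditions by a Staudinger/aza-Wittig sequence. Acidolysis of 9 would give the amine F8 (handled as its salt), and copper-catalysed diazo transfer (imidazole-1-sulfonyl azide, CuSO4, K2CO3) the azide F9. α′-Allylation as in step 7, now with one equivalent of base, would give the allyl azido ketone F10, and ozonolysis the azido keto aldehyde F11. PPh3 would convert the azide into the iminophosphorane, which closes onto the C9a ketone, and AcOH would complete the condensation with the aldehyde to pyrrole 13.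

**Step 4.** What may go wrong: slow capture of the zinc enolate by the π-allylpalladium complex (simple protonation instead) or eroded anti selectivity in either bond formation.
Fallback (sets out from 4, returns at 6): separate the two events. Copper-catalysed addition of EtMgBr (CuBr·SMe2) in the presence of Me3SiCl would give the trimethylsilyl enol ether F12. MeLi would regenerate the regiodefined lithium enolate, and SN2 allylation with allyl iodide in THF–DMPU would give 6.

## Further compounds

F1 | step 16 | tricyclic C11 alcohol (9R,10R,11R), desilylated 13 | CC[C@H]1[C@H](O)Cc2ccn3c2[C@@H]1CCCC3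
F2 | step 16 | tricyclic C11 ketone (9R,10R) | CC[C@H]1C(=O)Cc2ccn3c2[C@@H]1CCCC3
F3 | step 16 | methyl 2-[(9R,10R)-10-ethyl-11-oxo-tricycl-12-yl]propanoate (mixture at C12 and C13) | CC[C@H]1C(=O)C(C(C)C(=O)OC)c2ccn3c2[C@@H]1CCCC3
F4 | step 16 | cis-fused lactone D tetracycle without C3 side chain (C13 mixture) | CC[C@H]1[C@@H]2OC(=O)C(C)[C@@H]2c2ccn3c2[C@@H]1CCCC3
F5 | step 16 | cis-fused lactone D tetracycle without C3 side chain (9R,10R,11S,12R,13R) | CC[C@H]1[C@@H]2OC(=O)[C@H](C)[C@@H]2c2ccn3c2[C@@H]1CCCC3
F6 | step 17 | C18 epimer of 23 (18R) | CC[C@H]1[C@@H]2OC(=O)[C@H](C)[C@@H]2c2cc([C@H]3C[C@H](C)C(=O)O3)n3c2[C@@H]1CCCC3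
F7 | step 12 | methyl (2S)-4-(dimethylamino)-2-methyl-4-oxobutanoate | CN(C)C(=O)C[C@H](C)C(=O)OC
F8 | step 9 | (2R,3R,4R)-2-(4-aminobutyl)-4-[(tert-butyldimethylsilyl)oxy]-3-ethylcyclohexan-1-one | CC[C@H]1[C@H](O[Si](C)(C)C(C)(C)C)CCC(=O)[C@@H]1CCCCN
F9 | step 9 | (2R,3R,4R)-2-(4-azidobutyl)-4-[(tert-butyldimethylsilyl)oxy]-3-ethylcyclohexan-1-one | CC[C@H]1[C@H](O[Si](C)(C)C(C)(C)C)CCC(=O)[C@@H]1CCCCN=[N+]=[N-]
F10 | step 9 | (2R,3R,4R)-2-(4-azidobutyl)-4-[(tert-butyldimethylsilyl)oxy]-3-ethyl-6-(prop-2-en-1-yl)cyclohexan-1-one | CC[C@H]1[C@H](O[Si](C)(C)C(C)(C)C)CC(CC=C)C(=O)[C@@H]1CCCCN=[N+]=[N-]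
F11 | step 9 | (2R,3R,4R)-2-(4-azidobutyl)-4-[(tert-butyldimethylsilyl)oxy]-3-ethyl-6-(2-oxoethyl)cyclohexan-1-one | CC[C@H]1[C@H](O[Si](C)(C)C(C)(C)C)CC(CC=O)C(=O)[C@@H]1CCCCN=[N+]=[N-]
F12 | step 4 | trimethylsilyl enol ether of (3R,4R)-4-[(tert-butyldimethylsilyl)oxy]-3-ethylcyclohexanone | CC[C@H]1[C@H](O[Si](C)(C)C(C)(C)C)CCC(O[Si](C)(C)C)=C1
A1 | alternative 1 | trans-1-(but-3-en-1-yl)-6-ethyl-6,7-dihydro-1H-indole-7-carboxylic acid | CC[C@H]1C=Cc2ccn(CCC=C)c2[C@@H]1C(=O)O
A2 | alternative 1 | pyrrole-fused δ-lactone, 1-(but-3-en-1-yl)-4-[(1Z)-but-1-en-1-yl]-4,7-dihydropyrano[4,3-b]pyrrol-6(1H)-one | CC/C=C\[C@@H]1OC(=O)Cc2c1ccn2CCC=C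
A3 | alternative 2 | 7-oxo derivative of 23 | CC[C@H]1[C@@H]2OC(=O)[C@H](C)[C@@H]2c2cc([C@@H]3C[C@H](C)C(=O)O3)n3c2[C@@H]1CC(=O)CC3
A4 | alternative 2 | N–H pyrrole bis-lactone with a hexa-1,4-dien-3-one chain on C10 | C=CC(=O)/C=C/[C@@H](CC)[C@@H]1OC(=O)[C@H](C)[C@@H]1c2cc([C@@H]3C[C@H](C)C(=O)O3)[nH]c2
A5 | alternative 3 | 10-vinyl analogue of 23 | C=C[C@H]1[C@@H]2OC(=O)[C@H](C)[C@@H]2c2cc([C@@H]3C[C@H](C)C(=O)O3)n3c2[C@@H]1CCCC3
A6 | alternative 3 | pyrroloazepine with a C9 (E)-3-(trimethylsilyl)prop-1-enyl group and a C1 aldehyde ester chain | C[Si](C)(C)C/C=C/[C@H]1CCCCn2c1c([C@H](C=O)[C@@H](C)C(=O)OC)cc2[C@@H]3C[C@H](C)C(=O)O3
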